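Start from the amounts. Eta gets 1.17 M of reagent and beta 0.600 M, about twice as much, with the same substrates and free catalyst.

common to all: left-handed substrate 0.39 M; right-handed substrate 0.39 M; free catalyst 20 mM

|  | reagent | remark | time |
|---|---|---|---|
| Monday's | 0.45 M (fed, over 50 min) | run made earlier; the fed solution adds 0.50 times the starting volume |  |
| Friday's | 0.81 M (fed, over 50 min) | run made earlier; the fed solution adds 0.50 times the starting volume |  |
| Sunday's | 1.3 M (fed, over 50 min) | run made earlier; the fed solution adds 0.50 times the starting volume |  |
| eta | 1.17 M (fed, over 50 min) | the fed solution adds 0.50 times the starting volume | 2.5 h |
| beta | 0.600 M | everything together at the start, the whole solution of reagent included, so that from the start the volume is larger by 0.50 times the starting volume | 2.5 h |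

- Monday's (time / h: left-handed product / %): 0.200: 0.1; 0.500: 1.2; 1.00: 4.4; 2.50: 11.8
- Friday's (time / h: left-handed product / %): 0.667: 3.7; 1.33: 9.8; 2.00: 16.3; 2.50: 19.7
- Sunday's (time / h: left-handed product / %): 0.200: 0.8; 0.500: 2.9; 1.00: 10.7; 2.50: 29.0

(readings scatter by 0.5 percentage points)

- free catalyst is single-handed; left-handed substrate and right-handed substrate are mirror images of each other, charged as a racemate, each of them at the stated concentration
- charges are per starting volume, the dose included; the dosed solution carries all of it

1. the winner by amount of left-handed product, in percent of the left-handed substrate and right-handed substrate together charged; "neither" if no more than 2 percentage points parts them (eta / beta / neither)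
2. how much left-handed product is there at the end, in percent of the left-handed substrate and right-handed substrate together charged: eta
3. how much left-handed product is there at the end, in percent of the left-handed substrate and right-handed substrate together charged: beta

But does eta's charge count in full when it arrives over 50 min? Replace the rising curve by its mean. Take the feed as a straight climb to final strength, so its mean is half of that strength and you lose half the feeding time. Final strength is the charge over the final volume. Multiplied by the hours so counted, it gives eta 1.62 M·h, the reagent dose. With the volume growing, the exact mean is 0.567 of final strength, so this dose runs low by 2.69 %. Beta has no feed, so its dose is 1.00 M·h. Eta's lead shrinks to a factor of 1.62.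

What does a dose buy? Double the percentage read to get the fraction of the left-handed charge converted. Take minus the logarithm of the fraction left and divide by the dose. Each constant so read carries the scatter of its reading. At the last readings, Monday gives 0.431 /M/h, Friday 0.445 /M/h and Sunday 0.480 /M/h.

Eta's dose lies between Friday's and Sunday's, so I use their mean constant and get 26.4 %. Beta's lies between Monday's and Friday's, which gives 17.7 %. The gap of 8.7 percentage points is wider than the margin, so I commit to eta.

The forecast says eta, with 26.5 % for eta and 17 % for beta: "Eta wins, mainly because it has twice the reagent". Its beta stands lower than mine.

The flask gives eta, with 26.8 % for eta against 17.0 % for beta.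

    reagent + catalyst intermediate A → free catalyst + left-handed product (k = 0.180 /M/min)
    free catalyst + left-handed substrate ⇌ catalyst intermediate A (K = 40.0 /M, k = 32.0 /M/min)
    free catalyst → spent catalyst B (k = 0.0110 /min)
    reagent + free catalyst → spent catalyst A (k = 0.00730 /M/min)
    reagent + catalyst intermediate B → free catalyst + right-handed product (k = 0.00390 /M/min)
    free catalyst + right-handed substrate ⇌ catalyst intermediate B (K = 4.90 /M, k = 8.40 /M/min)

In beta at 0.926 h, catalyst intermediate A falls back 12 times faster than it goes on. In beta at 2.50 h it holds 59.2 % of the catalyst, more than any other form: it is the resting state.

Beta's result gives a constant of 0.415 /M/h. Beta left until 6.0 h has a dose of 2.40 M·h, which gives 31.5 %. That flask gives 29.4 %, with spent catalyst A and spent catalyst B together at 44.9 % of the catalyst.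

The numbers in the tables were generated by integration with constants of no real substance.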